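**Retrosynthetic overview**

1. The last disconnection is the bond between aromatic C2 and chain carbon C1′. It leads to p-benzoquinone 15 and the C20 (2E,6E)-allylstannane 14, joined by a BF3-mediated, redox-neutral quinone allylation that needs no protecting groups.
2. Enabling feature: ring A is a 1,4-dihydroxybenzene (O on C1 and C4), the reduced form of p-benzoquinone. At the quinone level its four CH carbons are equivalent electrophiles, while C1′, allylic to the C2′=C3′ alkene, can carry tin. Two natively nucleophilic carbons are thus united by reversing the polarity of the ring through its oxidation level.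
3. 14 comes from chloride 13 and allylic alcohol 11, which comes from Zr-catalysed methylalumination and formaldehyde trapping of enyne 9 (sets C2′=C3′ as E).
4. 9 comes from Negishi coupling of alkenyl iodide 5 with a homopropargylzinc; 5 comes from methylalumination and iodination of alkyne 3 (sets C6′=C7′ as E), itself made from dihydro-β-ionone 1.
5. Rings: no ring is closed. Cyclohexene ring B is bought intact in 1; ring A enters as the quinone and is aromatised in the last step.

Key step: step 8

Assumption: the target is achiral, so the only stereochemical elements to control are the two E trisubstituted alkenes (C2′=C3′ and C6′=C7′, chain numbered from the aryl-bound CH2) and the position of the tetrasubstituted ring alkene.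

**Route**

Step 1
Reactants: 1 dihydro-β-ionone [4-(2,6,6-trimethylcyclohex-1-en-1-yl)butan-2-one]
Product: 3 2-(but-3-yn-1-yl)-1,3,3-trimethylcyclohex-1-ene, via enol diethyl phosphate 2 (not isolated)
Conditions: LDA (1.05 equiv), THF, −78 °C; ClP(O)(OEt)2, −78 °C → rt; then LDA (2.3 equiv), THF, −78 °C → rt; H2O
Reagents that add atoms: none
Why: Kinetic deprotonation of the methyl group, O-phosphorylation and LDA-induced β-elimination of diethyl phosphate (enol phosphate route from a methyl ketone to a terminal alkyne) should give the alkyne, with acetylide formation pulling the elimination to the terminal position and the ring alkene untouched.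

Step 2
Reactants: 3 2-(but-3-yn-1-yl)-1,3,3-trimethylcyclohex-1-ene
Product: 5 2-[(3E)-4-iodo-3-methylbut-3-en-1-yl]-1,3,3-trimethylcyclohex-1-ene, via alkenylalane 4 (not isolated)
Conditions: Me3Al (2 equiv), Cp2ZrCl2 (0.25 equiv), CH2Cl2, 0 °C → rt; then I2, THF, −30 → 0 °C
Reagents that add atoms: trimethylaluminium, C[Al](C)C; iodine, II
Why: Zr-catalysed syn-methylalumination (Negishi carboalumination) places Me and Al cis with Al on the terminal carbon, and iodinolysis with retention fixes the E geometry of the future C6′=C7′ alkene, the tetrasubstituted ring alkene being inert to carbometalation.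

Step 3
Reactants: 5 2-[(3E)-4-iodo-3-methylbut-3-en-1-yl]-1,3,3-trimethylcyclohex-1-ene; 6 (4-bromobut-1-yn-1-yl)trimethylsilane
Product: 8 trimethyl[(5E)-6-methyl-8-(2,6,6-trimethylcyclohex-1-en-1-yl)oct-5-en-1-yn-1-yl]silane, via homopropargylzinc bromide 7 (not isolated)
Conditions: 6, Zn dust, LiCl, THF, 50 °C; then 5, Pd(PPh3)4 (5 mol %), THF, rt
Reagents that add atoms: none
Why: Negishi coupling of an (E)-alkenyl iodide with a primary homopropargylzinc reagent proceeds with retention of alkene geometry and outruns β-hydride elimination, so it should install the C4′–C5′ ethylene bridge together with a masked terminal alkyne for the next isoprene unit.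

Step 4
Reactants: 8 trimethyl[(5E)-6-methyl-8-(2,6,6-trimethylcyclohex-1-en-1-yl)oct-5-en-1-yn-1-yl]silane
Product: 9 2-[(3E)-3-methyloct-3-en-7-yn-1-yl]-1,3,3-trimethylcyclohex-1-ene
Conditions: K2CO3, MeOH, rt
Reagents that add atoms: none
Why: Base-mediated methanolysis of the alkynyl C–Si bond (protodesilylation) should free the terminal alkyne without touching the skipped alkenes.

Step 5
Reactants: 9 2-[(3E)-3-methyloct-3-en-7-yn-1-yl]-1,3,3-trimethylcyclohex-1-ene
Product: 11 (2E,6E)-3,7-dimethyl-9-(2,6,6-trimethylcyclohex-1-en-1-yl)nona-2,6-dien-1-ol, via alkenylalane 10 (not isolated)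
Conditions: Me3Al (2 equiv), Cp2ZrCl2 (0.25 equiv), CH2Cl2, rt; volatiles removed; then n-BuLi, THF/hexane, −78 °C; (CH2O)n, −78 °C → rt; aq. potassium sodium tartrate
Reagents that add atoms: trimethylaluminium, C[Al](C)C; formaldehyde (from paraformaldehyde), C=O
Why: A second syn-methylalumination sets the C2′=C3′ alkene as E, and conversion of the alkenylalane into its alanate with n-BuLi makes it nucleophilic enough to add to formaldehyde with retention, giving the allylic alcohol directly (Negishi carboalumination followed by hydroxymethylation).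

Step 6
Reactants: 11 (2E,6E)-3,7-dimethyl-9-(2,6,6-trimethylcyclohex-1-en-1-yl)nona-2,6-dien-1-ol
Product: 13 2-[(3E,7E)-9-chloro-3,7-dimethylnona-3,7-dien-1-yl]-1,3,3-trimethylcyclohex-1-ene, via allylic mesylate 12 (not isolated)
Conditions: MsCl, 2,4,6-collidine, LiCl, DMF, 0 °C; used crude
Reagents that add atoms: lithium chloride, [Li+].[Cl-]
Why: Collington–Meyers chlorination displaces the mesylate formed in the flask by chloride in an SN2 reaction at the primary allylic carbon under buffered, non-ionising conditions, so neither allylic transposition nor E/Z isomerisation is expected.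

Step 7
Reactants: 13 2-[(3E,7E)-9-chloro-3,7-dimethylnona-3,7-dien-1-yl]-1,3,3-trimethylcyclohex-1-ene
Product: 14 tributyl[(2E,6E)-3,7-dimethyl-9-(2,6,6-trimethylcyclohex-1-en-1-yl)nona-2,6-dien-1-yl]stannane
Conditions: Bu3SnLi (from Bu3SnH, LDA, THF, 0 °C), THF, −78 → −40 °C; filtration through Et3N-deactivated silica
Reagents that add atoms: tributyltin hydride (used as Bu3SnLi), CCCC[SnH](CCCC)CCCC
Why: SN2 substitution of a primary allylic chloride by a stannyl anion occurs at the unhindered α-carbon (the γ-carbon is fully substituted) and leaves the E alkene untouched, as is usual for polyprenyl chlorides.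

Step 8
Reactants: 14 tributyl[(2E,6E)-3,7-dimethyl-9-(2,6,6-trimethylcyclohex-1-en-1-yl)nona-2,6-dien-1-yl]stannane; 15 p-benzoquinone
Product: 18 jaspaquinol [2-[(2E,6E)-3,7-dimethyl-9-(2,6,6-trimethylcyclohex-1-en-1-yl)nona-2,6-dien-1-yl]benzene-1,4-diol], via quinol adduct 16 (not isolated), via dienone tautomer 17 (not isolated)
Conditions: 15 (1.5 equiv), BF3·OEt2 (3 equiv), CH2Cl2, −78 °C; 14 added slowly; −78 → −30 °C; cold quench, then aq. Na2S2O4 and aq. KF wash
Reagents that add atoms: none
Why: BF3 bound to one carbonyl oxygen of 15 makes that carbonyl carbon strongly electrophilic, and 14 attacks it through its γ-carbon C3′ with loss of the Bu3Sn group (SE2′, open transition state) to give the O-metalated quinol 16, which undergoes a charge-accelerated oxy-Cope-type [3,3] shift that breaks the bond from C3′ to the carbinol carbon and bonds C1′ to the neighbouring ring carbon (dienone 17), after which enolisation restores aromaticity. The closest known reaction type is the BF3-mediated allylation of p-quinones with allyl- and polyprenylstannanes, the established stannane route to polyprenylated quinones and hydroquinones. No ring is closed and no stereocentre survives (the transient quaternary carbon of 16 and the sp3 ring carbon of 17 are both erased), and because quinone plus allyl-anion equivalent equals hydroquinone, the step is redox-neutral and should deliver the free diol without protecting groups. The step needs linear (C1′) rather than branched (C3′) attachment, which the two successive allylic transpositions secure, and it needs the E geometry at C2′=C3′, which is re-formed in a chair-like transition state with the long chain from C4′ pseudo-equatorial and which this reaction class is known to preserve for all-E polyprenylstannanes. Mono-allylation should follow from the four equivalent CH positions of 15, from its excess and from the lower electrophilicity of any alkylated quinone formed by redox exchange, while the low temperature and cold quench should keep BF3 from cyclising the polyene or closing a chroman onto C3′. The Na2S2O4 wash returns any product oxidised by excess 15 to the hydroquinone, and KF removes tin as Bu3SnF.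

**Compound list**

1 | dihydro-β-ionone, 4-(2,6,6-trimethylcyclohex-1-en-1-yl)butan-2-one | CC(=O)CCC1=C(C)CCCC1(C)C | starting material
2 | diethyl 4-(2,6,6-trimethylcyclohex-1-en-1-yl)but-1-en-2-yl phosphate (enol phosphate) | C=C(CCC1=C(C)CCCC1(C)C)OP(=O)(OCC)OCC | intermediate
3 | 2-(but-3-yn-1-yl)-1,3,3-trimethylcyclohex-1-ene | C#CCCC1=C(C)CCCC1(C)C | intermediate
4 | dimethyl[(1E)-2-methyl-4-(2,6,6-trimethylcyclohex-1-en-1-yl)but-1-en-1-yl]alane | C[Al](C)/C=C(\C)CCC1=C(C)CCCC1(C)C | intermediate
5 | 2-[(3E)-4-iodo-3-methylbut-3-en-1-yl]-1,3,3-trimethylcyclohex-1-ene | I/C=C(\C)CCC1=C(C)CCCC1(C)C | intermediate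
6 | (4-bromobut-1-yn-1-yl)trimethylsilane | C[Si](C)(C)C#CCCBr | starting material
7 | [4-(trimethylsilyl)but-3-yn-1-yl]zinc bromide | C[Si](C)(C)C#CCC[Zn]Br | intermediate
8 | trimethyl[(5E)-6-methyl-8-(2,6,6-trimethylcyclohex-1-en-1-yl)oct-5-en-1-yn-1-yl]silane | CC1=C(CC/C(C)=C/CCC#C[Si](C)(C)C)C(C)(C)CCC1 | intermediate
9 | 2-[(3E)-3-methyloct-3-en-7-yn-1-yl]-1,3,3-trimethylcyclohex-1-ene | CC1=C(CC/C(C)=C/CCC#C)C(C)(C)CCC1 | intermediate
10 | [(1E,5E)-2,6-dimethyl-8-(2,6,6-trimethylcyclohex-1-en-1-yl)octa-1,5-dien-1-yl]dimethylalane | C[Al](C)/C=C(\C)CC/C=C(\C)CCC1=C(C)CCCC1(C)C | intermediate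
11 | (2E,6E)-3,7-dimethyl-9-(2,6,6-trimethylcyclohex-1-en-1-yl)nona-2,6-dien-1-ol | CC1=C(CC/C(C)=C/CC/C(C)=C/CO)C(C)(C)CCC1 | intermediate
12 | (2E,6E)-3,7-dimethyl-9-(2,6,6-trimethylcyclohex-1-en-1-yl)nona-2,6-dien-1-yl methanesulfonate | CC1=C(CC/C(C)=C/CC/C(C)=C/COS(C)(=O)=O)C(C)(C)CCC1 | intermediate
13 | 2-[(3E,7E)-9-chloro-3,7-dimethylnona-3,7-dien-1-yl]-1,3,3-trimethylcyclohex-1-ene | CC1=C(CC/C(C)=C/CC/C(C)=C/CCl)C(C)(C)CCC1 | intermediate
14 | tributyl[(2E,6E)-3,7-dimethyl-9-(2,6,6-trimethylcyclohex-1-en-1-yl)nona-2,6-dien-1-yl]stannane | CC1=C(CC/C(C)=C/CC/C(C)=C/C[Sn](CCCC)(CCCC)CCCC)C(C)(C)CCC1 | intermediate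
15 | p-benzoquinone, cyclohexa-2,5-diene-1,4-dione | O=C1C=CC(=O)C=C1 | starting material
16 | 4-hydroxy-4-[(6E)-3,7-dimethyl-9-(2,6,6-trimethylcyclohex-1-en-1-yl)nona-1,6-dien-3-yl]cyclohexa-2,5-dien-1-one (racemic; drawn as the free quinol, in the flask O-bound to Bu3Sn/BF3) | C=CC(C)(CC/C=C(\C)CCC1=C(C)CCCC1(C)C)C2(O)C=CC(=O)C=C2 | intermediate
17 | 6-[(2E,6E)-3,7-dimethyl-9-(2,6,6-trimethylcyclohex-1-en-1-yl)nona-2,6-dien-1-yl]-4-hydroxycyclohexa-2,4-dien-1-one (racemic; drawn as the free enol) | O=C1C=CC(O)=CC1C/C=C(\C)CC/C=C(\C)CCC2=C(C)CCCC2(C)C | intermediate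
18 | jaspaquinol, 2-[(2E,6E)-3,7-dimethyl-9-(2,6,6-trimethylcyclohex-1-en-1-yl)nona-2,6-dien-1-yl]benzene-1,4-diol | CC1=C(CC/C(C)=C/CC/C(C)=C/Cc2cc(O)ccc2O)C(C)(C)CCC1 | target

**Step count**

Total steps: 8. Longest linear sequence: 8 steps (1 → 18); compounds 6 and 15 are purchased.

**Steps most likely to fail, with fallbacks**

Step 8. The E geometry at C2′=C3′ may erode in the [3,3] shift. Redox exchange between the product and excess quinone may lead to a second allylation. The Lewis acid may also trigger cyclisation of the polyene or chroman closure. The fallback reverses the polarity of the union and sets out from chloride 13. Commercial 1,4-dimethoxybenzene is ortho-lithiated (n-BuLi, TMEDA, THF, 0 °C) to (2,5-dimethoxyphenyl)lithium F1. This is converted into the arylcopper reagent with CuBr·SMe2 and alkylated with 13 (SN2, alkene geometry untouched) to give 2-[(2E,6E)-3,7-dimethyl-9-(2,6,6-trimethylcyclohex-1-en-1-yl)nona-2,6-dien-1-yl]-1,4-dimethoxybenzene F2. Oxidative demethylation with (NH4)2Ce(NO3)6 in MeCN/H2O at 0 °C gives 2-[(2E,6E)-3,7-dimethyl-9-(2,6,6-trimethylcyclohex-1-en-1-yl)nona-2,6-dien-1-yl]cyclohexa-2,5-diene-1,4-dione F3. Reduction with aqueous Na2S2O4 in Et2O comes back to the route at target 18.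

Step 3. Zinc insertion into 6 may be incomplete, or slow transmetalation may allow reduction or homocoupling of the alkenyl iodide. The fallback builds the two-carbon bridge by epoxide opening and SN2 alkynylation instead of cross-coupling, and sets out from alkyne 3. Methylalumination as in step 2 gives alane 4, which is converted into its alanate with n-BuLi and opened onto ethylene oxide to give (3E)-4-methyl-6-(2,6,6-trimethylcyclohex-1-en-1-yl)hex-3-en-1-ol F4. Appel-type iodination (I2, PPh3, imidazole, CH2Cl2) gives 2-[(3E)-6-iodo-3-methylhex-3-en-1-yl]-1,3,3-trimethylcyclohex-1-ene F5. Displacement with LiC≡CH·H2NCH2CH2NH2 in DMSO at rt comes back to the route at enyne 9.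

Step 7. The stannyl anion may attack with allylic transposition, electron transfer may cause reductive dimerisation, and the allylstannane may be protodestannylated during isolation. The fallback makes the C–Sn bond through a π-allylpalladium intermediate and sets out from alcohol 11. Acetylation (Ac2O, pyridine, DMAP) gives (2E,6E)-3,7-dimethyl-9-(2,6,6-trimethylcyclohex-1-en-1-yl)nona-2,6-dien-1-yl acetate F6. Pd(PPh3)4-catalysed stannylation with Bu3SnAlEt2 (from Bu3SnLi and Et2AlCl) in THF at 0 °C → rt comes back to the route at stannane 14.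

Further compounds
F1 | step 8 | (2,5-dimethoxyphenyl)lithium | [Li]c1cc(OC)ccc1OC
F2 | step 8 | 2-[(2E,6E)-3,7-dimethyl-9-(2,6,6-trimethylcyclohex-1-en-1-yl)nona-2,6-dien-1-yl]-1,4-dimethoxybenzene | CC1=C(CC/C(C)=C/CC/C(C)=C/Cc2cc(OC)ccc2OC)C(C)(C)CCC1
F3 | step 8 | 2-[(2E,6E)-3,7-dimethyl-9-(2,6,6-trimethylcyclohex-1-en-1-yl)nona-2,6-dien-1-yl]cyclohexa-2,5-diene-1,4-dione | CC1=C(CC/C(C)=C/CC/C(C)=C/CC2=CC(=O)C=CC2=O)C(C)(C)CCC1
F4 | step 3 | (3E)-4-methyl-6-(2,6,6-trimethylcyclohex-1-en-1-yl)hex-3-en-1-ol | CC1=C(CC/C(C)=C/CCO)C(C)(C)CCC1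
F5 | step 3 | 2-[(3E)-6-iodo-3-methylhex-3-en-1-yl]-1,3,3-trimethylcyclohex-1-ene | CC1=C(CC/C(C)=C/CCI)C(C)(C)CCC1
F6 | step 7 | (2E,6E)-3,7-dimethyl-9-(2,6,6-trimethylcyclohex-1-en-1-yl)nona-2,6-dien-1-yl acetate | CC1=C(CC/C(C)=C/CC/C(C)=C/COC(C)=O)C(C)(C)CCC1
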